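**Strategy.** Both outer-ring C5–O bonds are disconnected, taking each 2,3-dibromo-4,5-dihydroxybenzyl ring back to a 2,3-dibromo-4-hydroxybenzyl ring. On these rings (C1 carries CH2, C2 and C3 carry Br, C4 carries OH) the C4 hydroxyl has only one free ortho carbon, C5, because C3 holds bromine; a hypervalent-iodine ortho-oxygenation can therefore place oxygen only where the target has it. One operation converts the bis-phenol into the bis-catechol through a bis-ortho-quinone that is reduced in the same flask. The precursor is a hexasubstituted 5-bromo-2,4,6-trimethoxybenzene core, inert to the oxidant, whose two benzylic arms end in 2,3-dibromophenols; it is assembled by double Friedel–Crafts benzylation, and BBr3 unmasks the phloroglucinol last.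

Key step: step 3

Assumption: formaldehyde is charged as paraformaldehyde, and each chloromethyl group takes up one formaldehyde and one hydrogen chloride with loss of water, so step 1 consumes two molecules of each. One mole of 2-iodoxybenzoic acid is taken to carry out the four-electron oxidation of one phenol ring, the iodine finishing monovalent as 2-iodobenzoic acid.

**Step 1**
Reactants: 1 2-bromo-1,3,5-trimethoxybenzene; 2 formaldehyde (two molecules incorporated); 3 hydrogen chloride (two molecules incorporated)
Product: 4 1-bromo-3,5-bis(chloromethyl)-2,4,6-trimethoxybenzene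
Conditions: 2 (6 equiv, as paraformaldehyde), 3 (gas, bubbled to saturation), AcOH, 0 °C to rt
Reagents that add atoms: none
Why: Blanc chloromethylation: each of the two free ring carbons lies between two methoxy groups and is strongly activated, so protonated formaldehyde should hydroxymethylate both and hydrogen chloride should turn the benzylic alcohols into chlorides, while excess formaldehyde and hydrogen chloride together with dilution disfavour capture of the benzylic cation by unreacted arene, and the hexasubstituted product cannot react further.

**Step 2**
Reactants: 4 1-bromo-3,5-bis(chloromethyl)-2,4,6-trimethoxybenzene; 5 2,3-dibromophenol (two molecules incorporated)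
Product: 6 4,4'-[(5-bromo-2,4,6-trimethoxy-1,3-phenylene)bis(methylene)]bis(2,3-dibromophenol)
Conditions: 5 (6 equiv), ZnCl2 (0.5 equiv), CH2Cl2–MeNO2, 0 °C to rt
Reagents that add atoms: none
Why: Friedel–Crafts benzylation: ZnCl2 should ionise each benzylic chloride to a cation stabilised by two ortho and one para methoxy groups, and this selective electrophile should attack the phenol para to the hydroxyl, its most activated carbon (the same para-to-oxygen preference seen in acylations of 2,3-dihalophenyl ethers), while the excess of 5 keeps one phenol from taking two benzyl groups and the fully substituted core cannot self-condense.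

**Step 3**
Reactants: 6 4,4'-[(5-bromo-2,4,6-trimethoxy-1,3-phenylene)bis(methylene)]bis(2,3-dibromophenol)
Product: 8 5,5'-[(5-bromo-2,4,6-trimethoxy-1,3-phenylene)bis(methylene)]bis(3,4-dibromobenzene-1,2-diol), via bis-ortho-quinone 7 (not isolated)
Conditions: IBX (2.5 equiv), DMF, rt, dark; then aq. Na2S2O4, 0 °C, same flask
Reagents that add atoms: 2-iodoxybenzoic acid (IBX), O=C1OI(=O)(O)c2ccccc12
Why: Each phenol oxygen should exchange onto the pentavalent iodine of IBX, an iodine-bound oxygen is then passed within this aryloxy-iodane to the ortho carbon C5 while iodine drops to the trivalent state, and the resulting catechol ester of trivalent iodine collapses to the ortho-quinone and monovalent 2-iodobenzoic acid, so that one mole of oxidant serves each ring before Na2S2O4 returns bis-quinone 7 to the bis-catechol. The closest known reaction type is the regioselective IBX ortho-oxygenation of phenols to ortho-quinones with reductive work-up. No ring closes and no stereocentre is formed. Regioselectivity is secured by the substrate, since C3 carries bromine and C1 carries the benzylic carbon, leaving C5 as the only position at which a quinone can form. Chemoselectivity rests on the central ring having neither a free hydroxyl nor a ring hydrogen, on the catechol being released only after the oxidant is quenched, and on prompt cold reduction, which forestalls isomerisation of the 4-benzyl ortho-quinone to a para-quinone methide. The bromine-bearing rings are less electron-rich than simple alkylphenols, so excess oxidant and a longer reaction time are planned.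

**Step 4**
Reactants: 8 5,5'-[(5-bromo-2,4,6-trimethoxy-1,3-phenylene)bis(methylene)]bis(3,4-dibromobenzene-1,2-diol)
Product: 9 vidalol B, 2-bromo-4,6-bis(2,3-dibromo-4,5-dihydroxybenzyl)benzene-1,3,5-triol
Conditions: BBr3 (10 equiv), CH2Cl2, −78 °C to rt; H2O quench under argon
Reagents that add atoms: none
Why: Lewis-acid ether cleavage with BBr3: the three methoxy groups, each twisted out of plane between two ortho substituents, should bind boron and lose methyl to bromide by SN2, the four catechol hydroxyls only consume reagent as borate esters that hydrolyse on quench, and aryl C–Br and diarylmethane C–C bonds are not touched under cold anhydrous conditions.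

**Compound list**
1 | 2-bromo-1,3,5-trimethoxybenzene | COc1cc(OC)c(Br)c(OC)c1 | starting material
2 | formaldehyde (used as paraformaldehyde) | C=O | starting material
3 | hydrogen chloride | Cl | starting material
4 | 1-bromo-3,5-bis(chloromethyl)-2,4,6-trimethoxybenzene | COc1c(Br)c(OC)c(CCl)c(OC)c1CCl | intermediate
5 | 2,3-dibromophenol | Oc1cccc(Br)c1Br | starting material
6 | 4,4'-[(5-bromo-2,4,6-trimethoxy-1,3-phenylene)bis(methylene)]bis(2,3-dibromophenol) | COc1c(Br)c(OC)c(Cc2ccc(O)c(Br)c2Br)c(OC)c1Cc1ccc(O)c(Br)c1Br | intermediate
7 | 5,5'-[(5-bromo-2,4,6-trimethoxy-1,3-phenylene)bis(methylene)]bis(3,4-dibromocyclohexa-3,5-diene-1,2-dione) (bis-ortho-quinone, not isolated) | COc1c(Br)c(OC)c(CC2=CC(=O)C(=O)C(Br)=C2Br)c(OC)c1CC1=CC(=O)C(=O)C(Br)=C1Br | intermediate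
8 | 5,5'-[(5-bromo-2,4,6-trimethoxy-1,3-phenylene)bis(methylene)]bis(3,4-dibromobenzene-1,2-diol) | COc1c(Br)c(OC)c(Cc2cc(O)c(O)c(Br)c2Br)c(OC)c1Cc1cc(O)c(O)c(Br)c1Br | intermediate
9 | vidalol B, 2-bromo-4,6-bis(2,3-dibromo-4,5-dihydroxybenzyl)benzene-1,3,5-triol | Oc1cc(Cc2c(O)c(Br)c(O)c(Cc3cc(O)c(O)c(Br)c3Br)c2O)c(Br)c(Br)c1O | target

Total step count: 4. Longest linear sequence: 4 steps (1 → 4 → 6 → 8 → 9).

**Steps most likely to fail**

Step 3. The bromine-deactivated phenols may exchange onto iodine and accept oxygen only sluggishly, so conversion may stop after one ring, and a long-lived ortho-quinone may isomerise to a quinone methide and add water at the benzylic carbon. The fallback sets out from 6 and replaces direct oxygenation by formylation and oxidative rearrangement. Chelation-controlled ortho-formylation (MgCl2, Et3N, (CH2O)n, MeCN, reflux) can only functionalise C5 of each outer ring and should give 5,5'-[(5-bromo-2,4,6-trimethoxy-1,3-phenylene)bis(methylene)]bis(3,4-dibromo-2-hydroxybenzaldehyde) F1. Dakin oxidation (H2O2, NaOH, degassed THF–H2O, 0 °C to rt, then acidification) should then convert each formyl group through the aryl formate into a hydroxyl, rejoining the route at 8.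

Step 2. The benzylic cation may attack the carbon ortho to the phenolic hydroxyl or the oxygen itself, and because two alkylations are needed even modest leakage would give a mixture of regioisomers. The fallback reverses the polarity of the bond formation and fixes the regiochemistry on a small molecule; it sets out from 5 and 1. Phenol 5 is methylated (MeI, K2CO3, acetone) to 2,3-dibromoanisole F2. Rieche formylation (Cl2CHOMe, TiCl4, CH2Cl2, 0 °C) para to the methoxy group should give 2,3-dibromo-4-methoxybenzaldehyde F3, from which any ortho isomer is removed at this stage. BBr3 in CH2Cl2 gives 2,3-dibromo-4-hydroxybenzaldehyde F4, and NaBH4 in MeOH–THF gives 2,3-dibromo-4-(hydroxymethyl)phenol F5. Two equivalents of F5 then alkylate the two free, doubly methoxy-flanked carbons of 1 under acid catalysis (BF3·OEt2 or p-TsOH, CH2Cl2), through the para-quinone methide or benzylic cation, rejoining the route at 6.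

Step 1. The mono-chloromethylated intermediate may ionise and be captured by unreacted arene, leading to diarylmethane oligomers, and the labile chlorides may hydrolyse during isolation. The fallback sets out from 1 and introduces the two carbons as deactivating formyl groups. Exhaustive Rieche formylation (excess Cl2CHOMe, TiCl4, CH2Cl2, 0 °C to reflux) should give 5-bromo-2,4,6-trimethoxybenzene-1,3-dicarbaldehyde F6. NaBH4 in MeOH–THF gives (5-bromo-2,4,6-trimethoxy-1,3-phenylene)dimethanol F7, and concentrated HCl in CH2Cl2 at 0 °C exchanges the activated benzylic hydroxyls for chloride, rejoining the route at 4.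

**Further compounds**
F1 | step 3 | 5,5'-[(5-bromo-2,4,6-trimethoxy-1,3-phenylene)bis(methylene)]bis(3,4-dibromo-2-hydroxybenzaldehyde) | COc1c(Br)c(OC)c(Cc2cc(C=O)c(O)c(Br)c2Br)c(OC)c1Cc1cc(C=O)c(O)c(Br)c1Br
F2 | step 2 | 2,3-dibromoanisole | COc1cccc(Br)c1Br
F3 | step 2 | 2,3-dibromo-4-methoxybenzaldehyde | COc1ccc(C=O)c(Br)c1Br
F4 | step 2 | 2,3-dibromo-4-hydroxybenzaldehyde | Oc1ccc(C=O)c(Br)c1Br
F5 | step 2 | 2,3-dibromo-4-(hydroxymethyl)phenol | OCc1ccc(O)c(Br)c1Br
F6 | step 1 | 5-bromo-2,4,6-trimethoxybenzene-1,3-dicarbaldehyde | COc1c(Br)c(OC)c(C=O)c(OC)c1C=O
F7 | step 1 | (5-bromo-2,4,6-trimethoxy-1,3-phenylene)dimethanol | COc1c(Br)c(OC)c(CO)c(OC)c1CO
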